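**Retrosynthetic overview**
1. Target 27 ⇒ diol 23: the Z-coumarate is built last on the primary alcohol (Steglich ester of a phosphonoacetic acid, Still–Gennari olefination with aldehyde 25, fluoride unmasking).
2. 23 ⇒ iodide 21 + chloroprene: the C12–C13 bond and the diene come from a new nickel-catalysed reductive alkyl–dienyl coupling.
3. 21 ⇒ bicyclic enone 15: C8 by methylcerium addition, C10 and C9 by cuprate addition/enolate alkylation, all on the convex β-face (this sets the cis ring fusion).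
4. 15 ⇒ ring A is closed last (Stork–Danheiser allylation, ring-closing metathesis) onto ring B, which is closed first by intramolecular Claisen condensation of keto ester 9.
5. 9 ⇒ ester 5 (prenol + hex-5-enoic acid): the C4–C5 bond and both stereocentres come from an enantioselective Ireland–Claisen rearrangement.

Assumption: the SMILES is read literally, i.e. a cis-fused decalin with 4R,5S,8R,9R,10S configuration in labdane numbering (C-labels in the Why lines use this numbering; β = the face of the C10 methyl), and [bis(2,2,2-trifluoroethoxy)phosphoryl]acetic acid and the (S,S)-bis-sulfonamide ligand of step 4 are taken as purchasable.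

**Step 1**
Reactants: 1 3-methylbut-2-en-1-ol (prenol); 2 hex-5-enoic acid
Product: 3 3-methylbut-2-en-1-yl hex-5-enoate
Conditions: dicyclohexylcarbodiimide, DMAP (cat.), CH2Cl2, 0 °C to rt
Reagents that add atoms: none
Why: Steglich esterification joins the two fragments without touching either alkene, and no stereocentre is formed.

**Step 2**
Reactants: 3
Product: 4 (2E)-4-hydroxy-3-methylbut-2-en-1-yl hex-5-enoate
Conditions: SeO2 (cat.), t-BuOOH, CH2Cl2, rt
Reagents that add atoms: tert-butyl hydroperoxide, CC(C)(C)OO (oxygen atom, passed on through SeO2)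
Why: Selenium dioxide allylic oxidation (ene reaction then 2,3-sigmatropic shift) hydroxylates only the E-methyl group of the trisubstituted alkene, which fixes the E geometry needed in step 4 and leaves the monosubstituted alkene alone.

**Step 3**
Reactants: 4
Product: 5 (2E)-4-{[tert-butyl(diphenyl)silyl]oxy}-3-methylbut-2-en-1-yl hex-5-enoate
Conditions: t-BuPh2SiCl, imidazole, DMF, rt
Reagents that add atoms: tert-butyl(chloro)diphenylsilane, CC(C)(C)[Si](Cl)(c1ccccc1)c1ccccc1
Why: Standard silylation of the primary allylic alcohol gives an ether that survives every step up to step 16.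

**Step 4**
Reactants: 5
Product: 8 methyl (2R)-2-[(2R)-1-{[tert-butyl(diphenyl)silyl]oxy}-2-methylbut-3-en-2-yl]hex-5-enoate, via boron ketene acetal 6 (not isolated), via carboxylic acid 7 (not isolated)
Conditions: (S,S)-bis-sulfonamide ligand, BBr3, CH2Cl2 (forms the bromoborane); then 5, Et3N, toluene/hexane, −78 °C then −20 °C; aqueous work-up; Me3SiCHN2, MeOH/toluene, 0 °C
Reagents that add atoms: trimethylsilyldiazomethane, C[Si](C)(C)C=[N+]=[N-] (ester methyl); boron tribromide, BrB(Br)Br, and the ligand, O=S(=O)(N[C@@H](c1ccccc1)[C@H](c1ccccc1)NS(=O)(=O)c1cc(C(F)(F)F)cc(C(F)(F)F)c1)c1cc(C(F)(F)F)cc(C(F)(F)F)c1, supply the boron group that is present only in 6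
Why: Reagent-controlled enantioselective Ireland–Claisen rearrangement through a chair transition state in which the E alkene puts CH2OSi equatorial and methyl axial and the ketene acetal (butenyl chain cis to the allyloxy oxygen) puts that chain axial, which sets the C4/C5 relative configuration, while the C2-symmetric (S,S)-diazaborolidine on oxygen shields one face of the ketene acetal and so sets the absolute configuration (the mirror-image ligand gives the mirror-image acid); the crude acid is methylated for the next steps.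

**Step 5**
Reactants: 8
Product: 9 methyl (2R)-2-[(2R)-1-{[tert-butyl(diphenyl)silyl]oxy}-2-methylbut-3-en-2-yl]-5-oxohexanoate
Conditions: PdCl2 (10 mol%), CuCl, O2 (1 atm), DMF/H2O, rt
Reagents that add atoms: water, O (carbonyl oxygen; O2 is the terminal oxidant)
Why: Tsuji–Wacker oxidation turns the unhindered monosubstituted alkene into the methyl ketone, while the vinyl group on the quaternary carbon is neopentylic and reacts far more slowly.

**Step 6**
Reactants: 9
Product: 10 (4R)-4-[(2R)-1-{[tert-butyl(diphenyl)silyl]oxy}-2-methylbut-3-en-2-yl]cyclohexane-1,3-dione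
Conditions: LiN(SiMe3)2 (2.2 equiv), THF, −78 °C to rt; then aq. HCl
Reagents that add atoms: none
Why: Intramolecular Claisen (Dieckmann-type) condensation of the methyl ketone enolate onto the ester closes ring B as a 1,3-dione, and the hindered C5 hydrogen stays in place because the base is used up by the far more acidic ketone and diketone positions.

**Step 7**
Reactants: 10
Product: 11 (6R)-6-[(2R)-1-{[tert-butyl(diphenyl)silyl]oxy}-2-methylbut-3-en-2-yl]-3-methoxycyclohex-2-en-1-one
Conditions: HC(OMe)3, TsOH (cat.), MeOH, rt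
Reagents that add atoms: trimethyl orthoformate, COC(OC)OC
Why: Acid-catalysed vinylogous ester formation under equilibrating conditions places the methoxy group on the carbonyl remote from the bulky C5 substituent, so the C10 carbonyl stays free.

**Step 8**
Reactants: 11
Product: 13 (4S)-4-[(2R)-1-{[tert-butyl(diphenyl)silyl]oxy}-2-methylbut-3-en-2-yl]-3-(prop-2-en-1-yl)cyclohex-2-en-1-one, via tertiary allylic alcohol 12 (not isolated)
Conditions: allylMgBr, THF, 0 °C; then 1 M HCl, 0 °C
Reagents that add atoms: allylmagnesium bromide, C=CC[Mg]Br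
Why: Stork–Danheiser sequence, in which 1,2-addition of the small allyl Grignard reagent to the C10 carbonyl and acid hydrolysis of the enol ether with loss of water transpose the enone and attach C1–C2 to C10 without touching C5.

**Step 9**
Reactants: 13
Product: 14 (4aS,5R)-5-({[tert-butyl(diphenyl)silyl]oxy}methyl)-5-methyl-4,4a,5,8-tetrahydronaphthalen-2(3H)-one
Conditions: second-generation Grubbs catalyst RuCl2(=CHPh)(PCy3)(1,3-dimesitylimidazolidin-2-ylidene) (5 mol%), CH2Cl2, 40 °C
Reagents that add atoms: none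
Why: Ring-closing metathesis between the allyl group on C10 and the vinyl group on C4 closes ring A as a cyclohexene, and the trisubstituted enone alkene does not take part.

**Step 10**
Reactants: 14
Product: 15 (4aS,5R)-5-({[tert-butyl(diphenyl)silyl]oxy}methyl)-5-methyl-4,4a,5,6,7,8-hexahydronaphthalen-2(3H)-one
Conditions: H2 (1 atm), RhCl(PPh3)3 (10 mol%), benzene, rt
Reagents that add atoms: none
Why: Homogeneous hydrogenation with Wilkinson's catalyst saturates the isolated disubstituted alkene of ring A and leaves the conjugated trisubstituted enone, as in the carvone case.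

**Step 11**
Reactants: 15
Product: 17 tert-butyl 2-[(1R,4aS,5R,8aS)-5-({[tert-butyl(diphenyl)silyl]oxy}methyl)-5,8a-dimethyl-2-oxodecahydronaphthalen-1-yl]acetate, via lithium enolate 16 (not isolated)
Conditions: Me2CuLi, Et2O, 0 °C; then BrCH2CO2t-Bu, HMPA, THF, −78 to −20 °C
Reagents that add atoms: lithium dimethylcuprate, [Li+].C[Cu-]C; tert-butyl bromoacetate, CC(C)(C)OC(=O)CBr
Why: Cuprate conjugate addition to the ring-fused enone delivers methyl to C10 on the face of the C5 hydrogen (axial attack that gives the cis-fused decalin, the other face being blocked by the syn-axial CH2OSi group on C4), and the enolate is then alkylated at C9 on the same convex β-face, anti to ring A, so that the C10 methyl and the C9 side chain end up cis.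

**Step 12**
Reactants: 17
Product: 19 tert-butyl 2-[(1R,2R,4aS,5R,8aS)-5-({[tert-butyl(diphenyl)silyl]oxy}methyl)-2,5,8a-trimethyl-2-[(triethylsilyl)oxy]decahydronaphthalen-1-yl]acetate, via dichlorocerium alkoxide 18 (not isolated)
Conditions: MeLi, CeCl3, THF, −78 °C; then Et3SiOTf, −78 to 0 °C
Reagents that add atoms: methyllithium, [Li]C (used as MeCeCl2); triethylsilyl trifluoromethanesulfonate, CC[Si](CC)(CC)OS(=O)(=O)C(F)(F)F; cerium trichloride, Cl[Ce](Cl)Cl, supplies the cerium that is present only in 18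
Why: Imamoto organocerium addition is selective for the ketone over the tert-butyl ester and does not enolise C9, and methyl enters equatorially from the convex β-face (the α-face is closed by the axial C1 methylene and the C4 substituent) to give the 8α-hydroxy-8β-methyl carbinol, which is silylated in the same flask.

**Step 13**
Reactants: 19
Product: 20 2-[(1R,2R,4aS,5R,8aS)-5-({[tert-butyl(diphenyl)silyl]oxy}methyl)-2,5,8a-trimethyl-2-[(triethylsilyl)oxy]decahydronaphthalen-1-yl]ethan-1-ol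
Conditions: LiAlH4, Et2O, 0 °C
Reagents that add atoms: none
Why: Hydride reduction of the tert-butyl ester gives the C12 primary alcohol while both silyl ethers stay intact.

**Step 14**
Reactants: 20
Product: 21 tert-butyl({(1R,4aS,5R,6R,8aS)-5-(2-iodoethyl)-1,4a,6-trimethyl-6-[(triethylsilyl)oxy]decahydronaphthalen-1-yl}methoxy)diphenylsilane
Conditions: I2, PPh3, imidazole, CH2Cl2, 0 °C
Reagents that add atoms: iodine, [I][I]
Why: Garegg–Samuelsson (Appel-type) iodination of the primary alcohol, with the tertiary hydroxyl masked so that no cyclic ether can form.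

**Step 15**
Reactants: 21
Product: 22 tert-butyl({(1R,4aS,5R,6R,8aS)-1,4a,6-trimethyl-5-(3-methylidenepent-4-en-1-yl)-6-[(triethylsilyl)oxy]decahydronaphthalen-1-yl}methoxy)diphenylsilane
Conditions: chloroprene (3 equiv, slow addition), NiBr2(MeOCH2CH2OMe) (10 mol%), 4,4′-di-tert-butyl-2,2′-bipyridine (12 mol%), Zn dust, DMA, rt
Reagents that add atoms: chloroprene (2-chlorobuta-1,3-diene), C=CC(Cl)=C
Why: Proposed new method: nickel-catalysed reductive cross-electrophile coupling of an unactivated primary alkyl iodide with chloroprene, in which bipyridine-ligated zerovalent nickel inserts into the activated dienyl carbon–chlorine bond to give a dienyl nickel chloride (divalent nickel), a monovalent nickel species abstracts iodine from 21 to give the primary C12 radical, radical capture gives a trivalent alkyl(dienyl)nickel that reductively eliminates the C12–C13 bond, and zinc returns nickel to its low-valent state, with slow addition of chloroprene to hold back direct radical addition to the diene and nickel-mediated diene oligomerisation; the closest known reactions are the nickel-catalysed reductive coupling of alkyl halides with alkenyl bromides and the NiCl2(dppp)-catalysed Kumada coupling of Grignard reagents with chloroprene.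

**Step 16**
Reactants: 22
Product: 23 (1R,2R,4aS,5R,8aS)-5-(hydroxymethyl)-2,5,8a-trimethyl-1-(3-methylidenepent-4-en-1-yl)decahydronaphthalen-2-ol
Conditions: Bu4NF, THF, 50 °C
Reagents that add atoms: none
Why: Fluoride-mediated desilylation removes the primary silyl ether and the tertiary triethylsilyl ether in one operation.

**Step 17**
Reactants: 23
Product: 24 [(1R,4aS,5R,6R,8aS)-6-hydroxy-1,4a,6-trimethyl-5-(3-methylidenepent-4-en-1-yl)decahydronaphthalen-1-yl]methyl 2-[bis(2,2,2-trifluoroethoxy)phosphoryl]acetate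
Conditions: (CF3CH2O)2P(O)CH2CO2H, dicyclohexylcarbodiimide, DMAP (cat.), CH2Cl2, 0 °C to rt
Reagents that add atoms: [bis(2,2,2-trifluoroethoxy)phosphoryl]acetic acid, OC(=O)CP(=O)(OCC(F)(F)F)OCC(F)(F)F
Why: Steglich esterification acylates only the primary alcohol because the tertiary C8 alcohol is too hindered.

**Step 18**
Reactants: 24; 25 4-{[tert-butyl(dimethyl)silyl]oxy}benzaldehyde
Product: 26 [(1R,4aS,5R,6R,8aS)-6-hydroxy-1,4a,6-trimethyl-5-(3-methylidenepent-4-en-1-yl)decahydronaphthalen-1-yl]methyl (2Z)-3-(4-{[tert-butyl(dimethyl)silyl]oxy}phenyl)prop-2-enoate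
Conditions: KN(SiMe3)2, 18-crown-6, THF, −78 °C
Reagents that add atoms: none
Why: Still–Gennari variant of the Horner–Wadsworth–Emmons olefination, in which the electron-poor trifluoroethyl phosphonate eliminates fast from the kinetically formed adduct and gives the Z cinnamate, while one equivalent of base deprotonates only the phosphonoacetate and not the tertiary alcohol.

**Step 19**
Reactants: 26
Product: 27 [(1R,4aS,5R,6R,8aS)-6-hydroxy-1,4a,6-trimethyl-5-(3-methylidenepent-4-en-1-yl)decahydronaphthalen-1-yl]methyl (2Z)-3-(4-hydroxyphenyl)prop-2-enoate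
Conditions: Bu4NF, AcOH, THF, 0 °C, in the dark
Reagents that add atoms: none
Why: Buffered fluoride cleavage of the aryl silyl ether frees the phenol without isomerising the Z alkene or touching the ester.

**Compound list**
1 | 3-methylbut-2-en-1-ol (prenol) | CC(C)=CCO | starting material
2 | hex-5-enoic acid | C=CCCCC(=O)O | starting material
3 | 3-methylbut-2-en-1-yl hex-5-enoate | C=CCCCC(=O)OCC=C(C)C | intermediate
4 | (2E)-4-hydroxy-3-methylbut-2-en-1-yl hex-5-enoate | C=CCCCC(=O)OC/C=C(\C)CO | intermediate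
5 | (2E)-4-{[tert-butyl(diphenyl)silyl]oxy}-3-methylbut-2-en-1-yl hex-5-enoate | C=CCCCC(=O)OC/C=C(\C)CO[Si](c1ccccc1)(c1ccccc1)C(C)(C)C | intermediate
6 | boron ketene acetal of 5, O-bound (4S,5S)-1,3-bis{[3,5-bis(trifluoromethyl)phenyl]sulfonyl}-4,5-diphenyl-1,3,2-diazaborolidin-2-yl group, butenyl chain cis to the allyloxy oxygen | C=CCC/C=C(\OC/C=C(\C)CO[Si](c1ccccc1)(c1ccccc1)C(C)(C)C)OB1N(S(=O)(=O)c2cc(C(F)(F)F)cc(C(F)(F)F)c2)[C@@H](c2ccccc2)[C@H](c2ccccc2)N1S(=O)(=O)c1cc(C(F)(F)F)cc(C(F)(F)F)c1 | intermediate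
7 | (2R)-2-[(2R)-1-{[tert-butyl(diphenyl)silyl]oxy}-2-methylbut-3-en-2-yl]hex-5-enoic acid | C=C[C@@](C)(CO[Si](c1ccccc1)(c1ccccc1)C(C)(C)C)[C@H](C(=O)O)CCC=C | intermediate
8 | methyl (2R)-2-[(2R)-1-{[tert-butyl(diphenyl)silyl]oxy}-2-methylbut-3-en-2-yl]hex-5-enoate | C=C[C@@](C)(CO[Si](c1ccccc1)(c1ccccc1)C(C)(C)C)[C@H](C(=O)OC)CCC=C | intermediate
9 | methyl (2R)-2-[(2R)-1-{[tert-butyl(diphenyl)silyl]oxy}-2-methylbut-3-en-2-yl]-5-oxohexanoate | C=C[C@@](C)(CO[Si](c1ccccc1)(c1ccccc1)C(C)(C)C)[C@H](C(=O)OC)CCC(C)=O | intermediate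
10 | (4R)-4-[(2R)-1-{[tert-butyl(diphenyl)silyl]oxy}-2-methylbut-3-en-2-yl]cyclohexane-1,3-dione | C=C[C@@](C)(CO[Si](c1ccccc1)(c1ccccc1)C(C)(C)C)[C@H]1CCC(=O)CC1=O | intermediate
11 | (6R)-6-[(2R)-1-{[tert-butyl(diphenyl)silyl]oxy}-2-methylbut-3-en-2-yl]-3-methoxycyclohex-2-en-1-one | C=C[C@@](C)(CO[Si](c1ccccc1)(c1ccccc1)C(C)(C)C)[C@H]1CCC(OC)=CC1=O | intermediate
12 | (6R)-6-[(2R)-1-{[tert-butyl(diphenyl)silyl]oxy}-2-methylbut-3-en-2-yl]-3-methoxy-1-(prop-2-en-1-yl)cyclohex-2-en-1-ol, both C1 epimers | C=C[C@@](C)(CO[Si](c1ccccc1)(c1ccccc1)C(C)(C)C)[C@H]1CCC(OC)=CC1(O)CC=C | intermediate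
13 | (4S)-4-[(2R)-1-{[tert-butyl(diphenyl)silyl]oxy}-2-methylbut-3-en-2-yl]-3-(prop-2-en-1-yl)cyclohex-2-en-1-one | C=C[C@@](C)(CO[Si](c1ccccc1)(c1ccccc1)C(C)(C)C)[C@H]1CCC(=O)C=C1CC=C | intermediate
14 | (4aS,5R)-5-({[tert-butyl(diphenyl)silyl]oxy}methyl)-5-methyl-4,4a,5,8-tetrahydronaphthalen-2(3H)-one | O=C1C=C2CC=C[C@@](C)(CO[Si](c3ccccc3)(c3ccccc3)C(C)(C)C)[C@H]2CC1 | intermediate
15 | (4aS,5R)-5-({[tert-butyl(diphenyl)silyl]oxy}methyl)-5-methyl-4,4a,5,6,7,8-hexahydronaphthalen-2(3H)-one | O=C1C=C2CCC[C@@](C)(CO[Si](c3ccccc3)(c3ccccc3)C(C)(C)C)[C@H]2CC1 | intermediate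
16 | lithium (4aS,5R,8aS)-5-({[tert-butyl(diphenyl)silyl]oxy}methyl)-5,8a-dimethyl-3,4,4a,5,6,7,8,8a-octahydronaphthalen-2-olate | [Li]OC1=C[C@@]2(C)CCC[C@@](C)(CO[Si](c3ccccc3)(c3ccccc3)C(C)(C)C)[C@H]2CC1 | intermediate
17 | tert-butyl 2-[(1R,4aS,5R,8aS)-5-({[tert-butyl(diphenyl)silyl]oxy}methyl)-5,8a-dimethyl-2-oxodecahydronaphthalen-1-yl]acetate | CC(C)(C)OC(=O)C[C@@H]1[C@@]2(C)CCC[C@@](C)(CO[Si](c3ccccc3)(c3ccccc3)C(C)(C)C)[C@H]2CCC1=O | intermediate
18 | dichlorocerium alkoxide of tert-butyl 2-[(1R,2R,4aS,5R,8aS)-5-({[tert-butyl(diphenyl)silyl]oxy}methyl)-2-hydroxy-2,5,8a-trimethyldecahydronaphthalen-1-yl]acetate | CC(C)(C)OC(=O)C[C@@H]1[C@@]2(C)CCC[C@@](C)(CO[Si](c3ccccc3)(c3ccccc3)C(C)(C)C)[C@H]2CC[C@@]1(C)O[Ce](Cl)Cl | intermediate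
19 | tert-butyl 2-[(1R,2R,4aS,5R,8aS)-5-({[tert-butyl(diphenyl)silyl]oxy}methyl)-2,5,8a-trimethyl-2-[(triethylsilyl)oxy]decahydronaphthalen-1-yl]acetate | CC(C)(C)OC(=O)C[C@@H]1[C@@]2(C)CCC[C@@](C)(CO[Si](c3ccccc3)(c3ccccc3)C(C)(C)C)[C@H]2CC[C@@]1(C)O[Si](CC)(CC)CC | intermediate
20 | 2-[(1R,2R,4aS,5R,8aS)-5-({[tert-butyl(diphenyl)silyl]oxy}methyl)-2,5,8a-trimethyl-2-[(triethylsilyl)oxy]decahydronaphthalen-1-yl]ethan-1-ol | OCC[C@@H]1[C@@]2(C)CCC[C@@](C)(CO[Si](c3ccccc3)(c3ccccc3)C(C)(C)C)[C@H]2CC[C@@]1(C)O[Si](CC)(CC)CC | intermediate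
21 | tert-butyl({(1R,4aS,5R,6R,8aS)-5-(2-iodoethyl)-1,4a,6-trimethyl-6-[(triethylsilyl)oxy]decahydronaphthalen-1-yl}methoxy)diphenylsilane | ICC[C@@H]1[C@@]2(C)CCC[C@@](C)(CO[Si](c3ccccc3)(c3ccccc3)C(C)(C)C)[C@H]2CC[C@@]1(C)O[Si](CC)(CC)CC | intermediate
22 | tert-butyl({(1R,4aS,5R,6R,8aS)-1,4a,6-trimethyl-5-(3-methylidenepent-4-en-1-yl)-6-[(triethylsilyl)oxy]decahydronaphthalen-1-yl}methoxy)diphenylsilane | C=CC(=C)CC[C@@H]1[C@@]2(C)CCC[C@@](C)(CO[Si](c3ccccc3)(c3ccccc3)C(C)(C)C)[C@H]2CC[C@@]1(C)O[Si](CC)(CC)CC | intermediate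
23 | (1R,2R,4aS,5R,8aS)-5-(hydroxymethyl)-2,5,8a-trimethyl-1-(3-methylidenepent-4-en-1-yl)decahydronaphthalen-2-ol | C=CC(=C)CC[C@@H]1[C@@]2(C)CCC[C@@](C)(CO)[C@H]2CC[C@@]1(C)O | intermediate
24 | [(1R,4aS,5R,6R,8aS)-6-hydroxy-1,4a,6-trimethyl-5-(3-methylidenepent-4-en-1-yl)decahydronaphthalen-1-yl]methyl 2-[bis(2,2,2-trifluoroethoxy)phosphoryl]acetate | C=CC(=C)CC[C@@H]1[C@@]2(C)CCC[C@@](C)(COC(=O)CP(=O)(OCC(F)(F)F)OCC(F)(F)F)[C@H]2CC[C@@]1(C)O | intermediate
25 | 4-{[tert-butyl(dimethyl)silyl]oxy}benzaldehyde | O=Cc1ccc(O[Si](C)(C)C(C)(C)C)cc1 | starting material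
26 | [(1R,4aS,5R,6R,8aS)-6-hydroxy-1,4a,6-trimethyl-5-(3-methylidenepent-4-en-1-yl)decahydronaphthalen-1-yl]methyl (2Z)-3-(4-{[tert-butyl(dimethyl)silyl]oxy}phenyl)prop-2-enoate | C=CC(=C)CC[C@@H]1[C@@]2(C)CCC[C@@](C)(COC(=O)/C=C\c3ccc(O[Si](C)(C)C(C)(C)C)cc3)[C@H]2CC[C@@]1(C)O | intermediate
27 | [(1R,4aS,5R,6R,8aS)-6-hydroxy-1,4a,6-trimethyl-5-(3-methylidenepent-4-en-1-yl)decahydronaphthalen-1-yl]methyl (2Z)-3-(4-hydroxyphenyl)prop-2-enoate | C=CC(=C)CC[C@@H]1[C@@]2(C)CCC[C@@](C)(COC(=O)/C=C\c3ccc(O)cc3)[C@H]2CC[C@@]1(C)O | target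

**Totals**
Total step count: 19. Longest linear sequence: 19 steps (1 and 2 to 27; aldehyde 25 and all reagents are bought).

**Steps most likely to fail**

Step 4 (the reagent-controlled Ireland–Claisen carries both the C4/C5 relative configuration and the absolute configuration). The fallback sets out from 5 and comes back at 8. Treating 5 with LDA and Me3SiCl in THF at −78 °C and warming to rt gives the achiral trimethylsilyl ketene acetal of 5 F1 (chain cis to the allyloxy oxygen). It rearranges through the same chair to the racemic trimethylsilyl 2-[1-{[tert-butyl(diphenyl)silyl]oxy}-2-methylbut-3-en-2-yl]hex-5-enoate F2, which acidic work-up hydrolyses to the racemic acid, that is 7 together with its enantiomer (2S)-2-[(2S)-1-{[tert-butyl(diphenyl)silyl]oxy}-2-methylbut-3-en-2-yl]hex-5-enoic acid F3. Classical resolution with 1-phenylethylamine (one antipode, chosen to give the less soluble salt with 7) crystallises the 1-phenylethanaminium salt of 7 F4 and leaves the 1-phenylethanaminium salt of the enantiomeric acid F5 in the mother liquor. Aqueous HCl returns 7, and Me3SiCHN2 gives 8.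

Step 12 (the C8 configuration depends on which face of the cis-decalone is open). The fallback sets out from 17 and comes back at 19; it puts oxygen rather than methyl on the open face. Methylenation with Zn, CH2Br2 and TiCl4 gives tert-butyl 2-[(1S,4aS,5R,8aR)-5-({[tert-butyl(diphenyl)silyl]oxy}methyl)-5,8a-dimethyl-2-methylidenedecahydronaphthalen-1-yl]acetate F6. Mukaiyama hydration (Co(acac)2, PhSiH3, O2, i-PrOH) adds hydrogen to the methylene carbon and traps the C8 radical with O2 on the face that a methyl nucleophile would have used, giving tert-butyl 2-[(1R,2R,4aS,5R,8aS)-5-({[tert-butyl(diphenyl)silyl]oxy}methyl)-2-hydroxy-2,5,8a-trimethyldecahydronaphthalen-1-yl]acetate F7. Et3SiOTf and 2,6-lutidine then give 19.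

Step 15 (the proposed new coupling; radical addition to chloroprene or diene oligomerisation may win). The fallback sets out from 21 and comes back at 22. It is the established copper-catalysed Kochi coupling: buta-1,3-dien-2-ylmagnesium chloride (from chloroprene and Mg in THF) with Li2CuCl4 (3 mol%) at −20 to 0 °C displaces the primary iodide and gives 22 directly. Both silyl ethers tolerate the Grignard reagent, and this fallback makes no new compound (F0).

**Further compounds**
F1 | step 4 | trimethylsilyl ketene acetal of 5, [(1-{[(2E)-4-{[tert-butyl(diphenyl)silyl]oxy}-3-methylbut-2-en-1-yl]oxy}hexa-1,5-dien-1-yl)oxy](trimethyl)silane, butenyl chain cis to the allyloxy oxygen | C=CCC/C=C(\OC/C=C(\C)CO[Si](c1ccccc1)(c1ccccc1)C(C)(C)C)O[Si](C)(C)C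
F2 | step 4 | racemic trimethylsilyl 2-[1-{[tert-butyl(diphenyl)silyl]oxy}-2-methylbut-3-en-2-yl]hex-5-enoate, (2R,2′R) and (2S,2′S) enantiomers 1:1 | C=C[C@@](C)(CO[Si](c1ccccc1)(c1ccccc1)C(C)(C)C)[C@H](C(=O)O[Si](C)(C)C)CCC=C.C=C[C@](C)(CO[Si](c1ccccc1)(c1ccccc1)C(C)(C)C)[C@@H](C(=O)O[Si](C)(C)C)CCC=C
F3 | step 4 | (2S)-2-[(2S)-1-{[tert-butyl(diphenyl)silyl]oxy}-2-methylbut-3-en-2-yl]hex-5-enoic acid (enantiomer of 7) | C=C[C@](C)(CO[Si](c1ccccc1)(c1ccccc1)C(C)(C)C)[C@@H](C(=O)O)CCC=C
F4 | step 4 | 1-phenylethanaminium (2R)-2-[(2R)-1-{[tert-butyl(diphenyl)silyl]oxy}-2-methylbut-3-en-2-yl]hex-5-enoate (the SMILES of F4 and F5 omit the configuration of the amine) | C=C[C@@](C)(CO[Si](c1ccccc1)(c1ccccc1)C(C)(C)C)[C@H](C(=O)[O-])CCC=C.CC([NH3+])c1ccccc1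
F5 | step 4 | 1-phenylethanaminium (2S)-2-[(2S)-1-{[tert-butyl(diphenyl)silyl]oxy}-2-methylbut-3-en-2-yl]hex-5-enoate | C=C[C@](C)(CO[Si](c1ccccc1)(c1ccccc1)C(C)(C)C)[C@@H](C(=O)[O-])CCC=C.CC([NH3+])c1ccccc1
F6 | step 12 | tert-butyl 2-[(1S,4aS,5R,8aR)-5-({[tert-butyl(diphenyl)silyl]oxy}methyl)-5,8a-dimethyl-2-methylidenedecahydronaphthalen-1-yl]acetate | CC(C)(C)OC(=O)C[C@@H]1[C@@]2(C)CCC[C@@](C)(CO[Si](c3ccccc3)(c3ccccc3)C(C)(C)C)[C@H]2CCC1=C
F7 | step 12 | tert-butyl 2-[(1R,2R,4aS,5R,8aS)-5-({[tert-butyl(diphenyl)silyl]oxy}methyl)-2-hydroxy-2,5,8a-trimethyldecahydronaphthalen-1-yl]acetate | CC(C)(C)OC(=O)C[C@@H]1[C@@]2(C)CCC[C@@](C)(CO[Si](c3ccccc3)(c3ccccc3)C(C)(C)C)[C@H]2CC[C@@]1(C)O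
F0 | step 15 | none | none
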